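## The problem

Target 15 is a trans-2-aryl-3-(hydroxymethyl)-2,3-dihydrobenzofuran. Benzene ring A (C3a–C7a, with the C7 methoxy group and the C5 3-hydroxypropyl chain) is fused through C3a and C7a to a dihydrofuran ring. C2 of that ring carries the syringyl ring B and C3 carries the C-γ hydroxymethyl group. The two adjacent stereocentres are C2 (S) and C3 (R), trans to each other. At the alcohol oxidation level C3 has no acidifying neighbour, so the trans relationship cannot be reached by late equilibration and has to be built in. C2 is a benzylic ether carbon para to the ring B phenol. Once that phenol is free, acid or strong base can open the C2–O1 bond through a quinone methide, so the phenol must stay masked until the last step, preferably by an electron-withdrawing group. One phenol and two primary alcohols must be told apart, and the two electron-rich arenes exclude strong oxidants and electrophiles late in the route. An oxygen-bearing C2 can control C3 if C3 is offered as the second carbon of an epoxide, because a stereospecific substitution then carries the epoxide geometry into the ring. The enabling feature is that the adjacent ring A carbons C3a and C7a are bonded to C3 and O1, which are the carbon and the oxygen of a 2,3-disubstituted epoxide opened at C3. Ring A also has what palladium/norbornene catalysis asks of an aryl iodide: one ortho substituent (the C7 methoxy group beside C7a) and one free ortho C–H (C3a).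

## Retrosynthesis

**15 back to 13.** No skeletal bond is cut; the phenol O–S bond and two O–Si bonds are removed. The phenol is unmasked last (14 to 15) because a free 4′-hydroxyl makes C2 ionisable. The two silyl ethers are removed one step earlier (13 to 14) under fluoride, which the aryl methanesulfonate survives. The mesylate is preferred to a benzyl or silyl ether because it withdraws electron density from ring B; the key step needs that.

**13 to iodide 5 and cis-epoxide 12.** The bonds C3–C3a and O1–C7a are cut together. Cutting O1–C2 instead would require a leaving group at the benzylic C2 and invite ionisation. Cutting C2–C3 would require an aldol-type union and a separate ring closure. The chosen cut removes the heterocycle in one operation and leaves C2, C3 and C-γ as one small chiral fragment, with all ring A carbons in a simple aryl iodide. The forward reaction must open 12 at C3 and not at the benzylic C2, do so with inversion, and then close O1–C7a at the carbon that carried iodine. The cis geometry of 12 then translates into the trans ring.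

**12 to Z-allylic alcohol 10 via 11.** The epoxide C–O bonds are cut. A Sharpless asymmetric epoxidation of 10 creates both stereocentres at once, suprafacially, so the Z geometry becomes the cis-epoxide 11. Silylation gives 12. The precursor is achiral. The forward step must give the (2S,3R) epoxy alcohol.

**10 to syringaldehyde 6 via 8, 9 and 7.** The C2=C3 bond is cut. A Still–Gennari olefination of aldehyde 7 gives the Z-enoate 8 directly, where a Wittig or standard phosphonate olefination would give the E isomer. Hydride reduction (through enal 9) gives 10. Aldehyde 7 is the mesylate of commercial syringaldehyde 6.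

**5 to dihydroconiferyl alcohol 1 via 4, 3 and 2.** The C7a–I bond is traced to the phenolic C–O bond of 1. Electrophilic iodination of a ring A arene would go to carbons activated by the methoxy group, not to C7a, so iodine is introduced by ipso exchange: triflate 2, boronate 3, iodide 4, then silyl ether 5. Commercial 1 already contains every carbon of ring A and the side chain.

## Roads not taken

**Alternative 1:** The cut runs across C2–C1′ and C3–C3a. The (E)-alkenylboronate A1, the ring B aryllithium A2 and the ring A bromide A3 would be joined in one palladium-catalysed conjunctive coupling (Pd(OAc)2, chiral MandyPhos). Ring B migrates from boron to C2 while palladium delivers ring A to C3 on the opposite face, giving the syn boronic ester A4 with both stereocentres set by the catalyst.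
- Merits: three simple achiral pieces, catalyst control, and a reaction class that is established for vinylboron ate complexes.
- Weak points: a β-substituted alkenylboronate and an electron-rich aryl electrophile flanked by a benzyloxy group are at the margin of that reaction. A4 does not yet contain the heterocycle. The C–B bond must be oxidised, the benzyl ethers removed and O1–C2 closed. The C–B bond of A4 has the orientation of the later C2–O1 bond, so an invertive closure would give the cis ring. An ionising closure gives up the catalyst-set C2 centre and relies on the trans preference. At least four steps follow the coupling.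
- Comparison: the key event is closer to established chemistry than step 10 and is catalyst-controlled, which the chosen plan cannot claim. Against this, the chosen plan forms both ring bonds and the ring in one operation, never remakes the C2–O bond after the epoxide stage, and ends with two deprotections.

**Alternative 2:** The cut lies inside ring A, at C3a–C7a and C6–C7. In precursor A5 the C2 oxygen carries a terminal alkyne (an ynol ether) and C3 carries a 2-furyl group with the side chain at furan C4. (Ph3P)AuNTf2 would activate the alkyne, the furan would attack and reorganise, and the benzene ring A and the dihydrofuran would form together. The furan oxygen emerges as the C7 phenol of A6, which still needs O-methylation, hydrogenolysis and desilylation.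
- Merits: the substitution pattern of ring A is written into the furan, the gold-catalysed furan–yne phenol synthesis is a known reaction class, and the key step has no regiochemical choice to make at C2 or C3.
- Weak points: both stereocentres must be made beforehand in an acyclic precursor by a separate asymmetric sequence. A secondary benzylic ynol ether is hard to prepare and prone to thermal retro-ene fragmentation and to ionisation at C2 under the Lewis-acidic catalyst. The route is the longest of the four.
- Comparison: this road is safer at the ring-forming event. The chosen plan is much shorter and uses ring A as purchased, at the price of a regiochemical risk in step 10.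

**Alternative 3:** The cut is C3–C3a, made by an aryl shift. The (2S)-flavanone A7 would be treated with PhI(OAc)2 in acidic trimethyl orthoformate. Enol ether formation and iodination at C3 are followed by migration of the ring A carbon from C4 to C3, contracting the pyranone to the dihydrofuran and leaving the old C4 as the methyl ester of the trans product A8. One LiAlH4 reduction would then convert the ester to the C-γ alcohol and cleave both pivalates.
- Merits: a known reaction class on flavanones, trans-selective, with a one-step endgame. In precedent and in length after the key step this road is better than the chosen plan.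
- Weak points: an enantioenriched A7 is needed, and the flavanone C2 centre is labile to retro-oxa-Michael ring opening under the acidic conditions of the rearrangement. A7 must be built linearly on ring A (acylation, chromone formation, asymmetric conjugate arylation). Dehydrogenation of the heterocycle and migration of ring B compete with the contraction.
- Comparison: the chosen plan has no precedent to match this. What it sets against it is convergence (two fragments of four and five steps joined late), a C2 centre that is never exposed to acid in an ionisable form, and both ring bonds made from simple fragments in one step.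

Key step: step 10

Remark: the target SMILES is read as the (2S,3R)-trans isomer; palladium-bound states of the catalytic cycle in step 10 are states of the catalyst, not isolable compounds, and are described in the text without numbers.

## Route

Step 1
Reactants: 1 dihydroconiferyl alcohol [4-(3-hydroxypropyl)-2-methoxyphenol]
Product: 2 4-(3-hydroxypropyl)-2-methoxyphenyl trifluoromethanesulfonate
Conditions: PhNTf2, K2CO3, DMF, rt
Reagents that add atoms: N-phenylbis(trifluoromethanesulfonimide), O=S(=O)(N(c1ccccc1)S(=O)(=O)C(F)(F)F)C(F)(F)F
Why: Phenol-selective O-triflation; only the phenoxide formed by K2CO3 attacks the N-triflyl imide, and the aliphatic hydroxyl is not acidic enough to react, so no protecting group is needed.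

Step 2
Reactants: 2 4-(3-hydroxypropyl)-2-methoxyphenyl trifluoromethanesulfonate
Product: 3 3-[3-methoxy-4-(4,4,5,5-tetramethyl-1,3,2-dioxaborolan-2-yl)phenyl]propan-1-ol
Conditions: B2pin2, PdCl2(dppf) (5 mol %), KOAc, 1,4-dioxane, 85 °C
Reagents that add atoms: bis(pinacolato)diboron, CC1(C)OB(OC1(C)C)B1OC(C)(C)C(C)(C)O1
Why: Miyaura borylation of an aryl triflate (oxidative addition of zerovalent palladium, acetate-assisted transmetalation, reductive elimination); free primary alcohols are tolerated.

Step 3
Reactants: 3 3-[3-methoxy-4-(4,4,5,5-tetramethyl-1,3,2-dioxaborolan-2-yl)phenyl]propan-1-ol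
Product: 4 3-(4-iodo-3-methoxyphenyl)propan-1-ol
Conditions: KI, CuI (10 mol %), 1,10-phenanthroline, MeOH/H2O, air, 80 °C
Reagents that add atoms: potassium iodide, [K+].[I-]
Why: Copper-catalysed iododeboronation (Chan–Lam-type halodeboronation); the aryl group passes from boron to copper, air oxidation raises copper to its trivalent state and C–I reductive elimination places iodine exactly at the former C–B carbon (C7a), which electrophilic iodination of the arene would not do.

Step 4
Reactants: 4 3-(4-iodo-3-methoxyphenyl)propan-1-ol
Product: 5 tert-butyl[3-(4-iodo-3-methoxyphenyl)propoxy]dimethylsilane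
Conditions: TBSCl, imidazole, CH2Cl2, rt
Reagents that add atoms: tert-butyldimethylsilyl chloride, CC(C)(C)[Si](C)(C)Cl
Why: Standard imidazole-mediated silylation of a primary alcohol; the aryl iodide is inert and the silyl ether removes the only free hydroxyl before the palladium step.

Step 5
Reactants: 6 syringaldehyde [4-hydroxy-3,5-dimethoxybenzaldehyde]
Product: 7 4-formyl-2,6-dimethoxyphenyl methanesulfonate
Conditions: MsCl, Et3N, CH2Cl2, 0 °C
Reagents that add atoms: methanesulfonyl chloride, CS(=O)(=O)Cl
Why: Sulfonylation of the acidic syringyl phenol; the mesylate survives base, hydride, peroxide and palladium and makes ring B electron-poor, which the epoxide chemistry needs.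

Step 6
Reactants: 7 4-formyl-2,6-dimethoxyphenyl methanesulfonate
Product: 8 methyl (Z)-3-[3,5-dimethoxy-4-(methanesulfonyloxy)phenyl]prop-2-enoate
Conditions: (CF3CH2O)2P(O)CH2CO2Me, KN(SiMe3)2, 18-crown-6, THF, −78 °C
Reagents that add atoms: methyl bis(2,2,2-trifluoroethoxy)phosphorylacetate, COC(=O)CP(=O)(OCC(F)(F)F)OCC(F)(F)F
Why: Still–Gennari olefination; the electron-poor phosphonate with a dissociated potassium counter-ion lets the oxaphosphetane collapse faster than it equilibrates, so an aromatic aldehyde gives the Z-enoate under kinetic control.

Step 7
Reactants: 8 methyl (Z)-3-[3,5-dimethoxy-4-(methanesulfonyloxy)phenyl]prop-2-enoate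
Product: 10 4-[(Z)-3-hydroxyprop-1-enyl]-2,6-dimethoxyphenyl methanesulfonate, via Z-enal 9 (not isolated)
Conditions: i-Bu2AlH (2.5 equiv), CH2Cl2, −78 °C; aq. potassium sodium tartrate
Reagents that add atoms: none
Why: DIBAL-H 1,2-reduction of the enoate through the aluminium hemiacetal and enal 9 to the allylic alcohol at low temperature, with the Z geometry retained; aryl sulfonates are not reduced under these conditions.

Step 8
Reactants: 10 4-[(Z)-3-hydroxyprop-1-enyl]-2,6-dimethoxyphenyl methanesulfonate
Product: 11 4-[(2R,3S)-3-(hydroxymethyl)oxiran-2-yl]-2,6-dimethoxyphenyl methanesulfonate (cis; equivalently the (2S,3R)-3-aryloxiran-2-ylmethanol)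
Conditions: Ti(OiPr)4 (1 equiv), L-(+)-diethyl tartrate (1.2 equiv), t-BuOOH, 4 Å MS, CH2Cl2, −20 °C
Reagents that add atoms: tert-butyl hydroperoxide, CC(C)(C)OO
Why: Sharpless asymmetric epoxidation; the allylic hydroxyl binds the titanium tartrate, which with the L-(+)-ligand delivers oxygen to the alkene face that gives the benzylic carbon R and the carbinol-bearing carbon S, and suprafacial addition to the Z-alkene makes the epoxide cis. Both stereocentres of the target (later C2 and C3) are created here, and the electron-poor aryl group protects the benzylic epoxide from titanium-assisted opening.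

Step 9
Reactants: 11 4-[(2R,3S)-3-(hydroxymethyl)oxiran-2-yl]-2,6-dimethoxyphenyl methanesulfonate
Product: 12 4-[(2R,3S)-3-{[tert-butyl(dimethyl)silyl]oxymethyl}oxiran-2-yl]-2,6-dimethoxyphenyl methanesulfonate
Conditions: TBSCl, imidazole, CH2Cl2, 0 °C to rt
Reagents that add atoms: tert-butyldimethylsilyl chloride, CC(C)(C)[Si](C)(C)Cl
Why: Silylation under weakly basic conditions that form no alkoxide, so Payne rearrangement of the epoxy alcohol is avoided; the silyl ether also blocks that rearrangement under the carbonate base of step 10.

Step 10
Reactants: 5 tert-butyl[3-(4-iodo-3-methoxyphenyl)propoxy]dimethylsilane; 12 4-[(2R,3S)-3-{[tert-butyl(dimethyl)silyl]oxymethyl}oxiran-2-yl]-2,6-dimethoxyphenyl methanesulfonate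
Product: 13 4-[(2S,3R)-3-{[tert-butyl(dimethyl)silyl]oxymethyl}-5-{3-[tert-butyl(dimethyl)silyl]oxypropyl}-7-methoxy-2,3-dihydro-1-benzofuran-2-yl]-2,6-dimethoxyphenyl methanesulfonate
Conditions: Pd(OAc)2 (10 mol %), XPhos (20 mol %), potassium 5-norbornene-2-carboxylate (0.5 equiv), Cs2CO3, NMP, 80 °C; 5 in excess
Reagents that add atoms: none
Why: Proposed new method: zerovalent palladium formed from Pd(OAc)2 and XPhos adds to the C–I bond of 5, the norbornene carboxylate inserts, and palladation of the only free ortho C–H (C3a) gives the divalent aryl–norbornyl palladacycle. This electron-rich palladium centre attacks C3 of epoxide 12 from the face opposite the C3–O bond, with the alkali cation assisting as a Lewis acid, and reductive elimination from the resulting tetravalent palladium alkyl forms C3–C3a with overall inversion at C3. With both ortho positions now substituted (C7 methoxy and the new C3 substituent), β-carbon elimination expels the norbornene and leaves an arylpalladium species at C7a that carries the C2 alkoxide. The dihydrofuran ring closes by C(aryl)–O reductive elimination from this six-membered oxapalladacycle (O1–C7a), which returns zerovalent palladium. The closest known reaction type is the palladium/norbornene ortho-alkylation/ipso-etherification of aryl iodides with terminal epoxides to 2-substituted 2,3-dihydrobenzofurans; new here is an internal, aryl-substituted epoxide opened at its non-benzylic carbon. C2 is carried unchanged from step 8 and C3 is set by the substrate: cis-epoxide geometry plus invertive opening places the silyloxymethyl group trans to the C2 aryl group, giving (2S,3R). The step needs opening at C3 over benzylic C2 and an invertive pathway not preceded by iodide opening of the epoxide; the mesyloxy group removes cation-stabilising donation at the benzylic carbon, the silyl ether is the least inductively deactivating oxygen substituent available at C-γ, and excess 5 keeps zerovalent palladium engaged in oxidative addition and away from the benzylic C–O bond.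

Step 11
Reactants: 13 4-[(2S,3R)-3-{[tert-butyl(dimethyl)silyl]oxymethyl}-5-{3-[tert-butyl(dimethyl)silyl]oxypropyl}-7-methoxy-2,3-dihydro-1-benzofuran-2-yl]-2,6-dimethoxyphenyl methanesulfonate
Product: 14 4-[(2S,3R)-3-(hydroxymethyl)-5-(3-hydroxypropyl)-7-methoxy-2,3-dihydro-1-benzofuran-2-yl]-2,6-dimethoxyphenyl methanesulfonate
Conditions: Bu4NF, THF, 0 °C to rt
Reagents that add atoms: none
Why: Fluoride-induced cleavage of both primary silyl ethers; aryl methanesulfonates are stable to Bu4NF at room temperature, so the phenol stays masked while the diol is released.

Step 12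
Reactants: 14 4-[(2S,3R)-3-(hydroxymethyl)-5-(3-hydroxypropyl)-7-methoxy-2,3-dihydro-1-benzofuran-2-yl]-2,6-dimethoxyphenyl methanesulfonate
Product: 15 4-[(2S,3R)-3-(hydroxymethyl)-5-(3-hydroxypropyl)-7-methoxy-2,3-dihydro-1-benzofuran-2-yl]-2,6-dimethoxyphenol (target)
Conditions: KOH, MeOH/H2O, 60 °C; then aq. NH4Cl
Reagents that add atoms: none
Why: Alkaline cleavage of the aryl methanesulfonate (hydroxide attack at sulfur or E1cB loss of sulfene) releases the phenoxide, which is protonated on work-up; no stereocentre is touched if the temperature stays moderate.

## Compound list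

1 | dihydroconiferyl alcohol, 4-(3-hydroxypropyl)-2-methoxyphenol | COc1cc(CCCO)ccc1O | starting material
2 | 4-(3-hydroxypropyl)-2-methoxyphenyl trifluoromethanesulfonate | COc1cc(CCCO)ccc1OS(=O)(=O)C(F)(F)F | intermediate
3 | 3-[3-methoxy-4-(4,4,5,5-tetramethyl-1,3,2-dioxaborolan-2-yl)phenyl]propan-1-ol | COc1cc(CCCO)ccc1B1OC(C)(C)C(C)(C)O1 | intermediate
4 | 3-(4-iodo-3-methoxyphenyl)propan-1-ol | COc1cc(CCCO)ccc1I | intermediate
5 | tert-butyl[3-(4-iodo-3-methoxyphenyl)propoxy]dimethylsilane | COc1cc(CCCO[Si](C)(C)C(C)(C)C)ccc1I | intermediate
6 | syringaldehyde, 4-hydroxy-3,5-dimethoxybenzaldehyde | COc1cc(C=O)cc(OC)c1O | starting material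
7 | 4-formyl-2,6-dimethoxyphenyl methanesulfonate | COc1cc(C=O)cc(OC)c1OS(C)(=O)=O | intermediate
8 | methyl (Z)-3-[3,5-dimethoxy-4-(methanesulfonyloxy)phenyl]prop-2-enoate | COC(=O)/C=C\c1cc(OC)c(OS(C)(=O)=O)c(OC)c1 | intermediate
9 | (Z)-3-[3,5-dimethoxy-4-(methanesulfonyloxy)phenyl]prop-2-enal (formed in step 7, not isolated) | O=C/C=C\c1cc(OC)c(OS(C)(=O)=O)c(OC)c1 | intermediate
10 | 4-[(Z)-3-hydroxyprop-1-enyl]-2,6-dimethoxyphenyl methanesulfonate | OC/C=C\c1cc(OC)c(OS(C)(=O)=O)c(OC)c1 | intermediate
11 | 4-[(2R,3S)-3-(hydroxymethyl)oxiran-2-yl]-2,6-dimethoxyphenyl methanesulfonate (cis) | COc1cc([C@H]2O[C@H]2CO)cc(OC)c1OS(C)(=O)=O | intermediate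
12 | 4-[(2R,3S)-3-{[tert-butyl(dimethyl)silyl]oxymethyl}oxiran-2-yl]-2,6-dimethoxyphenyl methanesulfonate (cis) | COc1cc([C@H]2O[C@H]2CO[Si](C)(C)C(C)(C)C)cc(OC)c1OS(C)(=O)=O | intermediate
13 | 4-[(2S,3R)-3-{[tert-butyl(dimethyl)silyl]oxymethyl}-5-{3-[tert-butyl(dimethyl)silyl]oxypropyl}-7-methoxy-2,3-dihydro-1-benzofuran-2-yl]-2,6-dimethoxyphenyl methanesulfonate | COc1cc([C@H]2Oc3c(OC)cc(CCCO[Si](C)(C)C(C)(C)C)cc3[C@@H]2CO[Si](C)(C)C(C)(C)C)cc(OC)c1OS(C)(=O)=O | intermediate
14 | 4-[(2S,3R)-3-(hydroxymethyl)-5-(3-hydroxypropyl)-7-methoxy-2,3-dihydro-1-benzofuran-2-yl]-2,6-dimethoxyphenyl methanesulfonate | COc1cc([C@H]2Oc3c(OC)cc(CCCO)cc3[C@@H]2CO)cc(OC)c1OS(C)(=O)=O | intermediate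
15 | 4-[(2S,3R)-3-(hydroxymethyl)-5-(3-hydroxypropyl)-7-methoxy-2,3-dihydro-1-benzofuran-2-yl]-2,6-dimethoxyphenol | COc1cc([C@H]2Oc3c(OC)cc(CCCO)cc3[C@@H]2CO)cc(OC)c1O | target

## Step count and least certain steps

Total: 12 steps. Longest linear sequence: 8 steps (steps 5–12, from syringaldehyde 6); the ring A branch contributes steps 1–4.

**Step 10 (key step).**
- What may go wrong: attack of the palladacycle at the benzylic carbon instead of C3, which is electronically the more usual site for aryl epoxides. Oxidative addition to a hindered internal epoxide may be so slow that the palladacycle is consumed by ipso termination without alkylation. Iodide may open the epoxide first and erode the stereospecificity. Zerovalent palladium may isomerise the aryl epoxide to a carbonyl compound.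
- Fallback (known chemistry only; sets out from 7 and 1, returns at 14): Wittig olefination of 7 with Ph3P=CHCO2Me should give the (E)-enoate F1, DIBAL-H reduction the (E)-allylic alcohol F2, and Sharpless epoxidation with L-(+)-diethyl tartrate (E-allylic alcohols being the most reliable substrate class) the trans-(2S,3S)-epoxy alcohol F3. Iodination of 1 ortho to the phenol with N-iodosuccinimide gives the iodophenol F4. The sodium phenoxide of F4 (NaOH, H2O/dioxane, 70 °C) opens F3 at the benzylic carbon with inversion, which here is the wanted regiochemistry, to give the erythro aryl ether triol F5 with O1–C2 in place. Bu2SnO-catalysed tosylation selects the primary hydroxyl of the 1,2-diol to give the tosylate F6, and K2CO3 in methanol closes the terminal epoxide F7 without touching C3. Iodine–lithium exchange with t-BuLi in THF at −100 °C (one extra equivalent for the free hydroxyl; at this temperature exchange should outrun deprotonation of the sulfonate methyl group) starts a Parham-type 5-exo cyclisation. The aryllithium at C3a opens the epoxide at C3 with inversion and leaves the oxygen on C-γ, which should give 14 directly with the trans (2S,3R) arrangement.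

**Step 8.**
- What may go wrong: incomplete facial selectivity and slow turnover, which are typical of Z-allylic alcohols because the aryl group cis to the carbinol crowds the titanium tartrate. Partner 5 is achiral, so any minor enantiomer of 11 would pass through to the enantiomer of 15 and could not be removed as a diastereomer.
- Fallback (sets out from 8, returns at 11): reagent-controlled Jacobsen epoxidation of the Z-enoate 8 with (R,R)-N,N′-bis(3,5-di-tert-butylsalicylidene)cyclohexane-1,2-diaminomanganese chloride (a salen complex of trivalent manganese), NaOCl and 4-phenylpyridine N-oxide in CH2Cl2 at 0 °C. This should give the cis-(2R,3R)-glycidic ester F8; any trans-epoxide formed by stepwise oxygen transfer is removed by chromatography. NaBH4 in methanol at 0 °C then reduces the activated ester to epoxy alcohol 11.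

**Step 12.**
- What may go wrong: once the phenoxide is present in hot hydroxide, reversible opening of the C2–O1 bond through a quinone methide can compete with slow cleavage of the hindered sulfonate. That would lead to epimerisation at C2 or loss of formaldehyde from C3.
- Fallback (sets out from 13, returns at 15): the order of deprotection is reversed and the mesylate is removed without hydroxide. LiN(iPr)2 in THF at −78 to 0 °C deprotonates the sulfonyl methyl group of 13, and loss of sulfene gives the bis-silylated phenol F10. Bu4NF buffered with acetic acid then removes both silyl ethers at room temperature to give 15.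

**Step 3.**
- What may go wrong: protodeboronation of the electron-rich boronate ortho to the methoxy group in hot aqueous methanol, or incomplete iodination.
- Fallback (sets out from 2, returns at 4): the boronate is bypassed. Stille-type stannylation of triflate 2 with Me3SnSnMe3, Pd(PPh3)4 and LiCl in dioxane at 100 °C gives the arylstannane F9, and iododestannylation with I2 in CH2Cl2 at 0 °C gives 4 by ipso substitution.

## Further compounds

F1 | step 10 | methyl (E)-3-[3,5-dimethoxy-4-(methanesulfonyloxy)phenyl]prop-2-enoate | COC(=O)/C=C/c1cc(OC)c(OS(C)(=O)=O)c(OC)c1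
F2 | step 10 | 4-[(E)-3-hydroxyprop-1-enyl]-2,6-dimethoxyphenyl methanesulfonate | OC/C=C/c1cc(OC)c(OS(C)(=O)=O)c(OC)c1
F3 | step 10 | 4-[(2S,3S)-3-(hydroxymethyl)oxiran-2-yl]-2,6-dimethoxyphenyl methanesulfonate (trans) | COc1cc([C@@H]2O[C@H]2CO)cc(OC)c1OS(C)(=O)=O
F4 | step 10 | 4-(3-hydroxypropyl)-2-iodo-6-methoxyphenol | COc1cc(CCCO)cc(I)c1O
F5 | step 10 | 4-{(1R,2S)-2,3-dihydroxy-1-[4-(3-hydroxypropyl)-2-iodo-6-methoxyphenoxy]propyl}-2,6-dimethoxyphenyl methanesulfonate | COc1cc([C@@H](Oc2c(I)cc(CCCO)cc2OC)[C@@H](O)CO)cc(OC)c1OS(C)(=O)=O
F6 | step 10 | (2S,3R)-3-[3,5-dimethoxy-4-(methanesulfonyloxy)phenyl]-2-hydroxy-3-[4-(3-hydroxypropyl)-2-iodo-6-methoxyphenoxy]propyl 4-methylbenzenesulfonate | COc1cc([C@@H](Oc2c(I)cc(CCCO)cc2OC)[C@@H](O)COS(=O)(=O)c2ccc(C)cc2)cc(OC)c1OS(C)(=O)=O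
F7 | step 10 | 4-{(R)-[4-(3-hydroxypropyl)-2-iodo-6-methoxyphenoxy][(2S)-oxiran-2-yl]methyl}-2,6-dimethoxyphenyl methanesulfonate | COc1cc([C@@H](Oc2c(I)cc(CCCO)cc2OC)[C@@H]2CO2)cc(OC)c1OS(C)(=O)=O
F8 | step 8 | methyl (2R,3R)-3-[3,5-dimethoxy-4-(methanesulfonyloxy)phenyl]oxirane-2-carboxylate (cis) | COc1cc([C@H]2O[C@H]2C(=O)OC)cc(OC)c1OS(C)(=O)=O
F9 | step 3 | 3-[3-methoxy-4-(trimethylstannyl)phenyl]propan-1-ol | COc1cc(CCCO)ccc1[Sn](C)(C)C
F10 | step 12 | 4-[(2S,3R)-3-{[tert-butyl(dimethyl)silyl]oxymethyl}-5-{3-[tert-butyl(dimethyl)silyl]oxypropyl}-7-methoxy-2,3-dihydro-1-benzofuran-2-yl]-2,6-dimethoxyphenol | COc1cc([C@H]2Oc3c(OC)cc(CCCO[Si](C)(C)C(C)(C)C)cc3[C@@H]2CO[Si](C)(C)C(C)(C)C)cc(OC)c1O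
A1 | alternative 1 | (E)-tert-butyldimethyl{[3-(4,4,5,5-tetramethyl-1,3,2-dioxaborolan-2-yl)prop-2-en-1-yl]oxy}silane | CC(C)(C)[Si](C)(C)OC/C=C/B1OC(C)(C)C(C)(C)O1
A2 | alternative 1 | (4-benzyloxy-3,5-dimethoxyphenyl)lithium | [Li]c1cc(OC)c(OCc2ccccc2)c(OC)c1
A3 | alternative 1 | {3-[4-(benzyloxy)-3-bromo-5-methoxyphenyl]propoxy}(tert-butyl)dimethylsilane | COc1cc(CCCO[Si](C)(C)C(C)(C)C)cc(Br)c1OCc1ccccc1
A4 | alternative 1 | syn-1,2-diaryl-3-silyloxypropyl pinacol boronate (ring B and boron on C2, ring A on C3) | COc1cc([C@H]([C@@H](CO[Si](C)(C)C(C)(C)C)c2cc(CCCO[Si](C)(C)C(C)(C)C)cc(OC)c2OCc2ccccc2)B2OC(C)(C)C(C)(C)O2)cc(OC)c1OCc1ccccc1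
A5 | alternative 2 | ethynyl ether of the 1-(4-benzyloxy-3,5-dimethoxyphenyl)-3-silyloxy-2-[4-(3-silyloxypropyl)furan-2-yl]propan-1-ol | COc1cc([C@@H](OC#C)[C@@H](CO[Si](C)(C)C(C)(C)C)c2cc(CCCO[Si](C)(C)C(C)(C)C)co2)cc(OC)c1OCc1ccccc1
A6 | alternative 2 | protected 7-hydroxy-2,3-dihydrobenzofuran (7-O-desmethyl target, bis-silyl ether, benzyl ether) | COc1cc([C@H]2Oc3c(O)cc(CCCO[Si](C)(C)C(C)(C)C)cc3[C@@H]2CO[Si](C)(C)C(C)(C)C)cc(OC)c1OCc1ccccc1
A7 | alternative 3 | (2S)-2-[3,5-dimethoxy-4-(pivaloyloxy)phenyl]-8-methoxy-6-[3-(pivaloyloxy)propyl]chroman-4-one | COc1cc([C@@H]2CC(=O)c3cc(CCCOC(=O)C(C)(C)C)cc(OC)c3O2)cc(OC)c1OC(=O)C(C)(C)C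
A8 | alternative 3 | methyl trans-2-aryl-2,3-dihydrobenzofuran-3-carboxylate dipivalate | COc1cc([C@H]2Oc3c(OC)cc(CCCOC(=O)C(C)(C)C)cc3[C@@H]2C(=O)OC)cc(OC)c1OC(=O)C(C)(C)C
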